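Ring A of the target is a hexasubstituted phloroglucinol in which O1 (on C8a) must be told apart from the C5 and C7 oxygens and must lie next to the C8 methyl. The route cuts ring A into a four-carbon unit (C8a, C6 with its prenyl group, C5, C4a) and a two-carbon unit (C8 with its methyl, C7). One thermal benzannulation of a 2-prenyl-3-siloxycyclobutenone with 1-siloxypropyne forms C8–C8a, C6–C7 and C4a–C8a. It should deliver a phenol whose only free hydroxyl is O1 and whose only unsubstituted carbon is C4a. Ring C is then built on exactly these two positions, and all protecting groups are silyl ethers removed together at the end.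

Key step: step 4

Remark: prenyl = 3-methylbut-2-en-1-yl, TIPS = triisopropylsilyl, TBS = tert-butyldimethylsilyl. The target has no stereocentre; the stereocentres of intermediates 11, 17 and 24 are formed racemic and are erased later. Ketene is assumed to be generated on demand from acetone in a pyrolysis generator.

Step 1
Reactants: 1 ethyl 4-methylpent-3-enoate
Product: 3 5-methyl-1-(triisopropylsilyloxy)hex-4-en-1-yne, via lithium ynolate 2 (not isolated)
Conditions: CH2Br2, lithium 2,2,6,6-tetramethylpiperidide, THF, −78 °C; then n-BuLi, −78 → 0 °C; then TIPSCl, −78 °C → rt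
Reagents that add atoms: dibromomethane, BrCBr; triisopropylsilyl chloride, CC(C)[Si](Cl)(C(C)C)C(C)C
Why: Kowalski ester homologation: LiCHBr2 should add to the ester at −78 °C faster than it removes the allylic α-proton, bromine–lithium exchange then triggers the 1,2-shift to the lithium ynolate, and the bulky silyl chloride traps it on oxygen.

Step 2
Reactants: 3 5-methyl-1-(triisopropylsilyloxy)hex-4-en-1-yne; 4 acetone
Product: 6 2-prenyl-3-(triisopropylsilyloxy)cyclobut-2-en-1-one, via ketene 5 (not isolated)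
Conditions: 4, hot-filament pyrolysis (ketene generator, ca. 700 °C); ketene stream into 3, CH2Cl2, 0 °C → rt
Reagents that add atoms: none
Why: [2+2] cycloaddition of ketene with an electron-rich siloxyalkyne is a known entry to 3-siloxycyclobutenones; the ketene carbonyl carbon bonds to the nucleophilic, prenyl-bearing alkyne carbon, and unactivated ketene should leave the isolated trisubstituted alkene alone.

Step 3
Reactants: 7 ethyl acetate
Product: 9 1-(triisopropylsilyloxy)propyne, via lithium ynolate 8 (not isolated)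
Conditions: CH2Br2, lithium 2,2,6,6-tetramethylpiperidide, THF, −78 °C; then n-BuLi, −78 → 0 °C; then TIPSCl, −78 °C → rt
Reagents that add atoms: dibromomethane, BrCBr; triisopropylsilyl chloride, CC(C)[Si](Cl)(C(C)C)C(C)C
Why: Kowalski ester homologation as in step 1, with O-silylation of lithium prop-1-ynolate by the hindered silyl chloride.

Step 4
Reactants: 6 2-prenyl-3-(triisopropylsilyloxy)cyclobut-2-en-1-one; 9 1-(triisopropylsilyloxy)propyne
Product: 14 2-methyl-4-prenyl-3,5-bis(triisopropylsilyloxy)phenol, via vinylketene 10 (not isolated), via 4-vinylcyclobutenone 11 (not isolated), via dienylketene 12 (not isolated), via cyclohexa-2,4-dienone 13 (not isolated)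
Conditions: 9 (1.5 equiv), PhMe, 110 °C, sealed tube, argon
Reagents that add atoms: none
Why: Heating opens cyclobutenone 6 by 4π electrocyclic ring opening to vinylketene 10, whose ketene C=C adds [2+2] to the siloxyalkyne to give 4-vinylcyclobutenone 11; a second 4π opening gives dienylketene 12, which closes to dienone 13 and tautomerises to the phenol. This is the Danheiser benzannulation of a cyclobutenone with a siloxyalkyne, here with a 3-siloxy group on the four-membered ring. Ring A is closed by a thermal disrotatory 6π electrocyclisation that forms C4a–C8a, and no stereocentre remains because the quaternary centre of 11 is lost on ring opening. The selectivity needed is the orientation of the ketene–alkyne [2+2]: the ketene carbonyl carbon (future C8a) must bond to the methyl-bearing alkyne carbon (future C8). Oxygen donation makes exactly that carbon, the one remote from the siloxy group, nucleophilic, so the methyl group ends between the new hydroxyl and C7–OTIPS. Because the hydroxyl comes from the ketene carbonyl while the other two oxygens arrive silylated, O1 is distinguished from O5 and O7 without any selective protection.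

Step 5
Reactants: 14 2-methyl-4-prenyl-3,5-bis(triisopropylsilyloxy)phenol; 15 (tert-butyldimethylsilyloxy)acetaldehyde
Product: 17 2-(tert-butyldimethylsilyloxy)-1-[2-hydroxy-3-methyl-5-prenyl-4,6-bis(triisopropylsilyloxy)phenyl]ethanol (racemic), via bromomagnesium phenolate 16 (not isolated)
Conditions: EtMgBr (1.0 equiv), Et2O, 0 °C; solvent exchange to PhMe; 15 (1.3 equiv), rt; H2O
Reagents that add atoms: none
Why: Ortho-specific hydroxyalkylation of a magnesium phenolate with an α-oxygenated aldehyde (Casiraghi-type chelation-controlled Friedel–Crafts reaction) should deliver the aldehyde through a six-membered magnesium chelate to C4a, the only free ring carbon, without acid that could touch the prenyl group; the carbinol centre forms racemic and is oxidised away in step 6.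

Step 6
Reactants: 17 2-(tert-butyldimethylsilyloxy)-1-[2-hydroxy-3-methyl-5-prenyl-4,6-bis(triisopropylsilyloxy)phenyl]ethanol
Product: 18 2-(tert-butyldimethylsilyloxy)-1-[2-hydroxy-3-methyl-5-prenyl-4,6-bis(triisopropylsilyloxy)phenyl]ethanone
Conditions: activated MnO2 (excess), CH2Cl2, rt, crude 17 used directly
Reagents that add atoms: none
Why: MnO2 oxidation of an electron-rich benzylic alcohol should give the hydrogen-bonded o-hydroxyaryl ketone while leaving the alkene, the phenol and the silyl ethers alone.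

Step 7
Reactants: 19 3,4-dihydroxybenzoic acid
Product: 21 3,4-bis(tert-butyldimethylsilyloxy)benzoic acid, via silyl ester 20 (not isolated)
Conditions: TBSCl (3.3 equiv), imidazole, DMF, rt; then AcOH/THF/H2O, rt
Reagents that add atoms: tert-butyldimethylsilyl chloride, CC(C)(C)[Si](C)(C)Cl
Why: Exhaustive silylation followed by selective hydrolysis of the labile silyl ester, which aqueous acetic acid cleaves while aryl TBS ethers persist.

Step 8
Reactants: 18 2-(tert-butyldimethylsilyloxy)-1-[2-hydroxy-3-methyl-5-prenyl-4,6-bis(triisopropylsilyloxy)phenyl]ethanone; 21 3,4-bis(tert-butyldimethylsilyloxy)benzoic acid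
Product: 23 2-[(tert-butyldimethylsilyloxy)acetyl]-6-methyl-4-prenyl-3,5-bis(triisopropylsilyloxy)phenyl 3,4-bis(tert-butyldimethylsilyloxy)benzoate, via acid chloride 22 (not isolated)
Conditions: 21, (COCl)2, DMF (cat.), CH2Cl2, 0 °C → rt; concentrate; then 18, Et3N, DMAP (cat.), CH2Cl2, 0 °C → rt
Reagents that add atoms: none
Why: Acid chloride formation and DMAP-catalysed O-acylation should occur at O1 because it is the only free hydroxyl in 18.

Step 9
Reactants: 23 2-[(tert-butyldimethylsilyloxy)acetyl]-6-methyl-4-prenyl-3,5-bis(triisopropylsilyloxy)phenyl 3,4-bis(tert-butyldimethylsilyloxy)benzoate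
Product: 24 1-[3,4-bis(tert-butyldimethylsilyloxy)phenyl]-2-(tert-butyldimethylsilyloxy)-3-[2-hydroxy-3-methyl-5-prenyl-4,6-bis(triisopropylsilyloxy)phenyl]propane-1,3-dione (racemic)
Conditions: LiN(SiMe3)2 (3 equiv), THF, −78 → 0 °C; AcOH quench
Reagents that add atoms: none
Why: Baker–Venkataraman rearrangement: the α-siloxy ketone enolate attacks the neighbouring aryl ester through a six-membered transition state (intramolecular Claisen condensation), which transfers the aroyl group from O1 to C3 and forms C2–C3; the C3 centre is racemic and becomes sp2 in step 10.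

Step 10
Reactants: 24 1-[3,4-bis(tert-butyldimethylsilyloxy)phenyl]-2-(tert-butyldimethylsilyloxy)-3-[2-hydroxy-3-methyl-5-prenyl-4,6-bis(triisopropylsilyloxy)phenyl]propane-1,3-dione
Product: 25 2-[3,4-bis(tert-butyldimethylsilyloxy)phenyl]-3-(tert-butyldimethylsilyloxy)-8-methyl-6-prenyl-5,7-bis(triisopropylsilyloxy)-4H-chromen-4-one
Conditions: camphorsulfonic acid (0.1 equiv), PhMe, 4 Å MS, 60 °C
Reagents that add atoms: none
Why: Acid-catalysed cyclodehydration of the o-hydroxyaryl 1,3-diketone through its cyclic hemiketal forms O1–C2; since O5 is still silylated, ring C can close only onto the oxygen next to the C8 methyl, and catalytic sulfonic acid in toluene should leave the aryl silyl ethers and the prenyl group intact.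

Step 11
Reactants: 25 2-[3,4-bis(tert-butyldimethylsilyloxy)phenyl]-3-(tert-butyldimethylsilyloxy)-8-methyl-6-prenyl-5,7-bis(triisopropylsilyloxy)-4H-chromen-4-one
Product: 26 8-methyl-6-prenylquercetin
Conditions: Bu4NF (6 equiv), AcOH (6 equiv), THF, 0 °C → rt, argon
Reagents that add atoms: none
Why: Fluoride-mediated global desilylation cleaves all five aryl and enol Si–O bonds, and the acetic acid buffer keeps the oxidation-prone polyphenol protonated.

Compound list
1 | ethyl 4-methylpent-3-enoate | CCOC(=O)CC=C(C)C | starting material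
2 | lithium 5-methylhex-4-en-1-yn-1-olate | [Li]OC#CCC=C(C)C | intermediate
3 | 5-methyl-1-(triisopropylsilyloxy)hex-4-en-1-yne | CC(C)=CCC#CO[Si](C(C)C)(C(C)C)C(C)C | intermediate
4 | acetone | CC(C)=O | starting material
5 | ketene | C=C=O | intermediate
6 | 2-prenyl-3-(triisopropylsilyloxy)cyclobut-2-en-1-one | CC(C)=CCC1=C(O[Si](C(C)C)(C(C)C)C(C)C)CC1=O | intermediate
7 | ethyl acetate | CCOC(C)=O | starting material
8 | lithium prop-1-yn-1-olate | [Li]OC#CC | intermediate
9 | 1-(triisopropylsilyloxy)propyne | CC#CO[Si](C(C)C)(C(C)C)C(C)C | intermediate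
10 | 2-prenyl-3-(triisopropylsilyloxy)buta-1,3-dien-1-one (vinylketene) | O=C=C(CC=C(C)C)C(=C)O[Si](C(C)C)(C(C)C)C(C)C | intermediate
11 | 2-methyl-4-prenyl-3-(triisopropylsilyloxy)-4-[1-(triisopropylsilyloxy)vinyl]cyclobut-2-en-1-one (racemic) | O=C1C(C)=C(O[Si](C(C)C)(C(C)C)C(C)C)C1(CC=C(C)C)C(=C)O[Si](C(C)C)(C(C)C)C(C)C | intermediate
12 | (3E)-2-methyl-4-prenyl-3,5-bis(triisopropylsilyloxy)hexa-1,3,5-trien-1-one (dienylketene, ketene and siloxyvinyl groups cis) | O=C=C(C)/C(O[Si](C(C)C)(C(C)C)C(C)C)=C(CC=C(C)C)\C(=C)O[Si](C(C)C)(C(C)C)C(C)C | intermediate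
13 | 2-methyl-4-prenyl-3,5-bis(triisopropylsilyloxy)cyclohexa-2,4-dien-1-one | CC1=C(O[Si](C(C)C)(C(C)C)C(C)C)C(CC=C(C)C)=C(O[Si](C(C)C)(C(C)C)C(C)C)CC1=O | intermediate
14 | 2-methyl-4-prenyl-3,5-bis(triisopropylsilyloxy)phenol | CC(C)=CCc1c(O[Si](C(C)C)(C(C)C)C(C)C)cc(O)c(C)c1O[Si](C(C)C)(C(C)C)C(C)C | intermediate
15 | (tert-butyldimethylsilyloxy)acetaldehyde | O=CCO[Si](C)(C)C(C)(C)C | starting material
16 | bromomagnesium 2-methyl-4-prenyl-3,5-bis(triisopropylsilyloxy)phenolate | CC(C)=CCc1c(O[Si](C(C)C)(C(C)C)C(C)C)cc(O[Mg]Br)c(C)c1O[Si](C(C)C)(C(C)C)C(C)C | intermediate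
17 | 2-(tert-butyldimethylsilyloxy)-1-[2-hydroxy-3-methyl-5-prenyl-4,6-bis(triisopropylsilyloxy)phenyl]ethanol (racemic) | CC(C)=CCc1c(O[Si](C(C)C)(C(C)C)C(C)C)c(C)c(O)c(C(O)CO[Si](C)(C)C(C)(C)C)c1O[Si](C(C)C)(C(C)C)C(C)C | intermediate
18 | 2-(tert-butyldimethylsilyloxy)-1-[2-hydroxy-3-methyl-5-prenyl-4,6-bis(triisopropylsilyloxy)phenyl]ethanone | CC(C)=CCc1c(O[Si](C(C)C)(C(C)C)C(C)C)c(C)c(O)c(C(=O)CO[Si](C)(C)C(C)(C)C)c1O[Si](C(C)C)(C(C)C)C(C)C | intermediate
19 | 3,4-dihydroxybenzoic acid | O=C(O)c1ccc(O)c(O)c1 | starting material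
20 | tert-butyldimethylsilyl 3,4-bis(tert-butyldimethylsilyloxy)benzoate | CC(C)(C)[Si](C)(C)OC(=O)c1ccc(O[Si](C)(C)C(C)(C)C)c(O[Si](C)(C)C(C)(C)C)c1 | intermediate
21 | 3,4-bis(tert-butyldimethylsilyloxy)benzoic acid | O=C(O)c1ccc(O[Si](C)(C)C(C)(C)C)c(O[Si](C)(C)C(C)(C)C)c1 | intermediate
22 | 3,4-bis(tert-butyldimethylsilyloxy)benzoyl chloride | O=C(Cl)c1ccc(O[Si](C)(C)C(C)(C)C)c(O[Si](C)(C)C(C)(C)C)c1 | intermediate
23 | 2-[(tert-butyldimethylsilyloxy)acetyl]-6-methyl-4-prenyl-3,5-bis(triisopropylsilyloxy)phenyl 3,4-bis(tert-butyldimethylsilyloxy)benzoate | CC(C)=CCc1c(O[Si](C(C)C)(C(C)C)C(C)C)c(C)c(OC(=O)c2ccc(O[Si](C)(C)C(C)(C)C)c(O[Si](C)(C)C(C)(C)C)c2)c(C(=O)CO[Si](C)(C)C(C)(C)C)c1O[Si](C(C)C)(C(C)C)C(C)C | intermediate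
24 | 1-[3,4-bis(tert-butyldimethylsilyloxy)phenyl]-2-(tert-butyldimethylsilyloxy)-3-[2-hydroxy-3-methyl-5-prenyl-4,6-bis(triisopropylsilyloxy)phenyl]propane-1,3-dione (racemic, drawn as the diketo form) | CC(C)=CCc1c(O[Si](C(C)C)(C(C)C)C(C)C)c(C)c(O)c(C(=O)C(O[Si](C)(C)C(C)(C)C)C(=O)c2ccc(O[Si](C)(C)C(C)(C)C)c(O[Si](C)(C)C(C)(C)C)c2)c1O[Si](C(C)C)(C(C)C)C(C)C | intermediate
25 | 2-[3,4-bis(tert-butyldimethylsilyloxy)phenyl]-3-(tert-butyldimethylsilyloxy)-8-methyl-6-prenyl-5,7-bis(triisopropylsilyloxy)-4H-chromen-4-one | CC(C)=CCc1c(O[Si](C(C)C)(C(C)C)C(C)C)c(C)c2oc(-c3ccc(O[Si](C)(C)C(C)(C)C)c(O[Si](C)(C)C(C)(C)C)c3)c(O[Si](C)(C)C(C)(C)C)c(=O)c2c1O[Si](C(C)C)(C(C)C)C(C)C | intermediate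
26 | 8-methyl-6-prenylquercetin, 2-(3,4-dihydroxyphenyl)-3,5,7-trihydroxy-8-methyl-6-(3-methylbut-2-enyl)-4H-chromen-4-one | CC(C)=CCc1c(O)c(C)c2oc(-c3ccc(O)c(O)c3)c(O)c(=O)c2c1O | target

Total step count: 11. Longest linear sequence: 9 steps (steps 1, 2, 4, 5, 6, 8, 9, 10, 11).

Steps most likely to fail

Step 4. The push–pull cyclobutenone may open only at temperatures where the prenyl-substituted vinylketene dimerises or acylates the product phenol faster than the alkyne intercepts it. The fallback moves the prenyl group from the four-membered ring to the alkyne and relocates the free hydroxyl by a silyl relay; it sets out from ynolate 8 and alkyne 3 and returns at 14. Ynolate 8 would be trapped with TBSCl to give 1-(tert-butyldimethylsilyloxy)propyne F1. Ketene from 4, as in step 2, would convert it into 3-(tert-butyldimethylsilyloxy)-2-methylcyclobut-2-en-1-one F2. Heating F2 with 3 in toluene should give 5-(tert-butyldimethylsilyloxy)-4-methyl-2-prenyl-3-(triisopropylsilyloxy)phenol F3, whose free hydroxyl is the future C5–OH. Silylation with TIPSOTf and 2,6-lutidine would give tert-butyldimethyl[2-methyl-4-prenyl-3,5-bis(triisopropylsilyloxy)phenoxy]silane F4. Selective cleavage of the less hindered and more labile aryl TBS ether (Cs2CO3, DMF/H2O, rt) should then free O1 and give 14.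

Step 5. Carbon–carbon bond formation at C4a, crowded by the neighbouring OTIPS group, may be slow, and the electron-rich o-hydroxybenzylic alkoxide may lose water to an o-quinone methide. The fallback replaces the phenolate as carbon nucleophile by an aryllithium and an intramolecular acyl transfer; it sets out from 14 and returns at 18, bypassing step 6 as well. Bromination with NBS (CH2Cl2, −78 °C) should give 6-bromo-2-methyl-4-prenyl-3,5-bis(triisopropylsilyloxy)phenol F5. Acylation of O1 with (tert-butyldimethylsilyloxy)acetyl chloride (Et3N, DMAP) would give 2-bromo-6-methyl-4-prenyl-3,5-bis(triisopropylsilyloxy)phenyl (tert-butyldimethylsilyloxy)acetate F6. Bromine–lithium exchange with t-BuLi (2 equiv, THF, −100 °C) should trigger an anionic Fries 1,3 O→C acyl shift to ketone 18; the intramolecular transfer is expected to outrun silyl migration from the neighbouring oxygen to carbon.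

Step 10. Acid may protonate the prenyl double bond or remove the C5 silyl ether before ring closure, which would allow chroman formation or closure onto the wrong oxygen. The fallback replaces acid-catalysed dehydration by base-mediated elimination of an activated hemiketal; it sets out from 24 and returns at 25. Trifluoroacetic anhydride and pyridine (CH2Cl2, 0 °C → rt) should acylate the cyclic hemiketal form of 24 to give 2-[3,4-bis(tert-butyldimethylsilyloxy)phenyl]-3-(tert-butyldimethylsilyloxy)-8-methyl-4-oxo-6-prenyl-5,7-bis(triisopropylsilyloxy)chroman-2-yl trifluoroacetate F7, which is not isolated. Pyridine then removes the C3 proton and expels trifluoroacetate to give 25 without any free Brønsted acid.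

Further compounds
F1 | step 4 | 1-(tert-butyldimethylsilyloxy)propyne | CC#CO[Si](C)(C)C(C)(C)C
F2 | step 4 | 3-(tert-butyldimethylsilyloxy)-2-methylcyclobut-2-en-1-one | CC1=C(O[Si](C)(C)C(C)(C)C)CC1=O
F3 | step 4 | 5-(tert-butyldimethylsilyloxy)-4-methyl-2-prenyl-3-(triisopropylsilyloxy)phenol | CC(C)=CCc1c(O)cc(O[Si](C)(C)C(C)(C)C)c(C)c1O[Si](C(C)C)(C(C)C)C(C)C
F4 | step 4 | tert-butyldimethyl[2-methyl-4-prenyl-3,5-bis(triisopropylsilyloxy)phenoxy]silane | CC(C)=CCc1c(O[Si](C(C)C)(C(C)C)C(C)C)cc(O[Si](C)(C)C(C)(C)C)c(C)c1O[Si](C(C)C)(C(C)C)C(C)C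
F5 | step 5 | 6-bromo-2-methyl-4-prenyl-3,5-bis(triisopropylsilyloxy)phenol | CC(C)=CCc1c(O[Si](C(C)C)(C(C)C)C(C)C)c(Br)c(O)c(C)c1O[Si](C(C)C)(C(C)C)C(C)C
F6 | step 5 | 2-bromo-6-methyl-4-prenyl-3,5-bis(triisopropylsilyloxy)phenyl (tert-butyldimethylsilyloxy)acetate | CC(C)=CCc1c(O[Si](C(C)C)(C(C)C)C(C)C)c(Br)c(OC(=O)CO[Si](C)(C)C(C)(C)C)c(C)c1O[Si](C(C)C)(C(C)C)C(C)C
F7 | step 10 | 2-[3,4-bis(tert-butyldimethylsilyloxy)phenyl]-3-(tert-butyldimethylsilyloxy)-8-methyl-4-oxo-6-prenyl-5,7-bis(triisopropylsilyloxy)chroman-2-yl trifluoroacetate (mixture of racemic diastereomers) | CC(C)=CCc1c(O[Si](C(C)C)(C(C)C)C(C)C)c(C)c2OC(OC(=O)C(F)(F)F)(c3ccc(O[Si](C)(C)C(C)(C)C)c(O[Si](C)(C)C(C)(C)C)c3)C(O[Si](C)(C)C(C)(C)C)C(=O)c2c1O[Si](C(C)C)(C(C)C)C(C)C
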